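**Late fall.** Late in both earlier runs, in which Q turns into the product E over the catalyst Z, the sum E + Q was still falling. In the alpha run it went from 28.9% to 22.2% of the charge, and in the zeta run from 40.0% to 20.4%.

| flask | Q | Z | temperature | remark | time |
|---|---|---|---|---|---|
| alpha | 28 mM | 0.5 mol% | 58 °C | run made earlier |  |
| zeta | 44 mM | 0.5 mol% | 74 °C | run made earlier |  |
| Sunday's | 20 mM | 0.5 mol% |  | at 50 °C until 8.0 d, from then on at 80 °C | 25 d |
| Saturday's | 20 mM | 0.5 mol% | 80 °C |  | 25 d |
| Friday's | 20 mM | 0.5 mol% | 50 °C |  | 25 d |

- alpha (time / d: E / %, Q / %): 8.00: 20.8, 8.1; 15.0: 20.2, 8.2; 25.0: 19.1, 7.9; 40.0: 17.3, 8.1; 80.0: 14.0, 8.2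
- zeta (time / d: E / %, Q / %): 2.50: 31.4, 8.6; 8.00: 27.3, 7.4; 15.0: 26.0, 8.3; 20.0: 20.3, 5.4; 30.0: 16.7, 3.7

(readings scatter by 1 percentage point)



- the best flask by amount of E, in percent of the Q charged; "all alike" if 1.5 percentage points covers them all (Sunday's / Saturday's / Friday's / all alike)
- amount of E at the end, in percent of the Q charged, Sunday's
- amount of E at the end, in percent of the Q charged, Saturday's
- amount of E at the end, in percent of the Q charged, Friday's

**Drain rate.** I called the rate of that fall the drain rate λ: the natural logarithm of the first sum over the last, divided by the days between, which treats the fall as pseudo-first-order. These readings gave 0.00366 /d for alpha and 0.0245 /d for zeta, so zeta drained faster. The two runs differ in charge as well as temperature, but I credited the difference to temperature and assumed the same factor per degree throughout, which gave a drain rate of 0.0499 /d at 80 °C and 0.00142 /d at 50 °C.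

**Bench rule.** The bench rule I tried here was that, at the same charge of Q and Z, a hotter flask tops out at more E. I took each first reading of E back to the start with λ, which gave a top of 21.4% for alpha and 33.4% for zeta. Their charges differ too, but I credited the rise to temperature. Carried the same way, the top became 39.4% at 80 °C and 17.2% at 50 °C.

**The border.** The rule stops where the extra drain has eaten the higher top. That border is the logarithm of the ratio of the tops over the difference of the drain rates, 17.2 d of hot time. Saturday's flask stays hot past it, and Sunday's, hot for 17.0 d, sits on it. I assumed that Sunday's flask reaches the hot top soon after the change. My reckoning gave 16.7% for Sunday's, 11.3% for Saturday's and 16.6% for Friday's. In that reckoning Sunday's and Friday's were level, with Saturday's lower.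

**The result.** The forecast, which differed from mine, named Friday's as best, with 10% for Sunday's, 14% for Saturday's and 15.5% for Friday's, and said of the sudden loss in zeta: “It may be a delayed event, and alpha does not show it.” The flasks gave 19.5% in Sunday's, 13.5% in Saturday's and 15.6% in Friday's, so the best was Sunday's.

    Q + Z ⇌ E + Z, rate k1*[Q]*[Z] forward; the back reaction follows from the equilibrium constant (K = 1.80, k = 7.71 /M/min, Ea = 47.0 kJ/mol, ΔH = 28.0 kJ/mol)
    E ⇌ D (K = 4.49, k = 7.72 × 10⁻⁴ /min, Ea = 118 kJ/mol, ΔH = −39.0 kJ/mol)
    Q → X (k = 1.13 × 10⁻⁵ /min, Ea = 107 kJ/mol)
    (constants at 50 °C)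

**The check.** In Friday's flask the half-life of E by its forward step into D alone was 0.62 d, short against the 25 d, and at the end D stood at 70.6% beside E at 15.6%. Sunday's E stood above Saturday's by a factor of 1.44, and λ at 80 °C over the 8.0 d of difference in hot time had given 1.49. For the flask like Friday's kept at 65 °C, λ and the top carried down from 80 °C to that temperature gave E of 21.1%, and that flask held E of 21.0%.

(The earlier runs and the new flask are calculated from invented constants; the scatter is artificial.)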